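**Strategy.** The route rests on cutting the O1–C8a bond of ring C. The feature used is that ring A bears oxygens para to each other on C5 and C8 while O1 sits on C8a, the carbon beside the ketone-bearing C4a; raised to the quinone level, C8a becomes the electrophilic β-position of an acylquinone. One operation therefore oxidises a 4-methoxyphenol with PhI(OAc)2, lets the side-chain enol oxygen add to C8a, and returns ring A as the hydroquinone with ring C in place. The substrate is the enol of an α-formyl deoxybenzoin carrying C5–OMe, free C8–OH, C8a–H and a 2'-O-MOM chromenyl ring B, made by α-arylation of a ring-A acetophenone with a ring-B bromide.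

Key step: step 13

Remark: isoflavone numbering (O1, C2–C8a; primes for ring B) is used for all intermediates; the target has no stereocentre, so none has to be set.

**Route**

Step 1
Reactants: 1 2,5-dihydroxyacetophenone
Product: 2 1-[2-hydroxy-5-(triisopropylsilyloxy)phenyl]ethanone
Conditions: TIPSCl (1.05 equiv), imidazole, DMF, 0 °C to rt
Reagents that add atoms: triisopropylsilyl chloride (TIPSCl), CC(C)[Si](Cl)(C(C)C)C(C)C
Why: Selective phenol silylation should take only the C5 hydroxyl, because the other phenol is held in the hydrogen bond to the ortho acetyl group, and the TIPS ether chosen withstands the later basic steps yet leaves with fluoride without harm to a MOM ether or a chromene.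

Step 2
Reactants: 2 1-[2-hydroxy-5-(triisopropylsilyloxy)phenyl]ethanone
Product: 3 1-[3-bromo-2-hydroxy-5-(triisopropylsilyloxy)phenyl]ethanone
Conditions: NBS (1.0 equiv), MeCN, 0 °C to rt
Reagents that add atoms: N-bromosuccinimide (NBS), O=C1CCC(=O)N1Br
Why: Electrophilic aromatic bromination should go ortho to the free phenol, the strongest activator, since its para position is blocked and C3 is its only open ortho site.

Step 3
Reactants: 3 1-[3-bromo-2-hydroxy-5-(triisopropylsilyloxy)phenyl]ethanone
Product: 4 1-[3-bromo-2-methoxy-5-(triisopropylsilyloxy)phenyl]ethanone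
Conditions: MeI, K2CO3, dry acetone, reflux
Reagents that add atoms: iodomethane, CI
Why: Williamson ether synthesis on the chelated phenol should proceed without enolising the ketone or attacking the hindered silyl ether, and it installs the methyl ether that later keeps the C5 oxygen out of ring closure.

Step 4
Reactants: 4 1-[3-bromo-2-methoxy-5-(triisopropylsilyloxy)phenyl]ethanone; 5 2-methylbut-3-yn-2-ol
Product: 6 1-[3-(3-hydroxy-3-methylbut-1-ynyl)-2-methoxy-5-(triisopropylsilyloxy)phenyl]ethanone
Conditions: Pd(PPh3)2Cl2 (3 mol%), CuI (5 mol%), Et3N/DMF, degassed, 80 °C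
Reagents that add atoms: none
Why: Sonogashira coupling of an aryl bromide with a terminal propargylic alcohol is a robust pairing that tolerates the ketone and the silyl ether.

Step 5
Reactants: 6 1-[3-(3-hydroxy-3-methylbut-1-ynyl)-2-methoxy-5-(triisopropylsilyloxy)phenyl]ethanone
Product: 7 1-[3-(3-hydroxy-3-methylbutyl)-2-methoxy-5-(triisopropylsilyloxy)phenyl]ethanone (ring-A ketone)
Conditions: H2 (1 atm), 10% Pd/C, EtOAc, rt
Reagents that add atoms: none
Why: Heterogeneous catalytic hydrogenation should saturate the alkyne to the 3-hydroxy-3-methylbutyl chain while the aryl ketone, aryl silyl ether and tertiary alcohol stay inert at 1 atm in a neutral solvent.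

Step 6
Reactants: 8 resorcinol; 9 3-methylbut-2-enoic acid
Product: 10 7-hydroxy-2,2-dimethylchroman-4-one
Conditions: P2O5/MeSO3H, 70 °C
Reagents that add atoms: none
Why: Friedel–Crafts acylation at C4 of resorcinol followed in the same pot by intramolecular oxa-Michael addition is the long-established one-pot chromanone synthesis.

Step 7
Reactants: 10 7-hydroxy-2,2-dimethylchroman-4-one
Product: 11 7-(methoxymethoxy)-2,2-dimethylchroman-4-one
Conditions: MOMCl, iPr2NEt, CH2Cl2, 0 °C to rt
Reagents that add atoms: chloromethyl methyl ether (MOMCl), COCCl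
Why: Acetal protection of the acidic phenol as the MOM ether gives a group that survives hydride, strong base, zerovalent palladium, fluoride and the iodane and leaves with dilute acid at the end.

Step 8
Reactants: 11 7-(methoxymethoxy)-2,2-dimethylchroman-4-one
Product: 12 6-bromo-7-(methoxymethoxy)-2,2-dimethylchroman-4-one
Conditions: NBS (1.05 equiv), MeCN, 0 °C to rt
Reagents that add atoms: N-bromosuccinimide (NBS), O=C1CCC(=O)N1Br
Why: Electrophilic aromatic bromination of a 2,4-dialkoxyaryl ketone should go to C6, ortho to one alkoxy group and para to the other, because C8 between the two oxygens is hindered once the phenol is an ether.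

Step 9
Reactants: 12 6-bromo-7-(methoxymethoxy)-2,2-dimethylchroman-4-one
Product: 13 6-bromo-7-(methoxymethoxy)-2,2-dimethylchroman-4-ol (racemic)
Conditions: NaBH4, MeOH/THF, 0 °C
Reagents that add atoms: none
Why: Borohydride reduction of the aryl ketone should be clean, and the C4 carbinol centre, formed as a racemate, is removed in the next step so it needs no control.

Step 10
Reactants: 13 6-bromo-7-(methoxymethoxy)-2,2-dimethylchroman-4-ol (racemic)
Product: 14 6-bromo-7-(methoxymethoxy)-2,2-dimethyl-2H-chromene (ring-B bromide)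
Conditions: MsCl, Et3N (excess), CH2Cl2, 0 °C to reflux
Reagents that add atoms: none
Why: Mesylation and base-induced elimination through the oxygen-stabilised benzylic position should give the 2H-chromene without the acid that a direct dehydration needs and that the MOM ether would not survive.

Step 11
Reactants: 7 1-[3-(3-hydroxy-3-methylbutyl)-2-methoxy-5-(triisopropylsilyloxy)phenyl]ethanone; 14 6-bromo-7-(methoxymethoxy)-2,2-dimethyl-2H-chromene
Product: 15 1-[3-(3-hydroxy-3-methylbutyl)-2-methoxy-5-(triisopropylsilyloxy)phenyl]-2-[7-(methoxymethoxy)-2,2-dimethyl-2H-chromen-6-yl]ethan-1-one (deoxybenzoin)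
Conditions: Pd2(dba)3 (2.5 mol%), Xantphos (6 mol%), NaOtBu (2.5 equiv), THF, 70 °C
Reagents that add atoms: none
Why: Palladium-catalysed α-arylation of a ketone enolate (Buchwald–Hartwig type) with a catalyst system selective for mono-arylation of aryl methyl ketones should work here, since the ortho MOM-oxy group of 14 blocks a second arylation, the tertiary alkoxide is no competent coupling partner and the trisubstituted chromene olefin is too hindered for a Heck reaction.

Step 12
Reactants: 15 deoxybenzoin
Product: 17 (Z)-3-hydroxy-1-[5-hydroxy-3-(3-hydroxy-3-methylbutyl)-2-methoxyphenyl]-2-[7-(methoxymethoxy)-2,2-dimethyl-2H-chromen-6-yl]prop-2-en-1-one (key-step precursor), via silyl-protected formyl ketone 16 (not isolated)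
Conditions: HCO2Et (10 equiv), NaH (4 equiv), THF, 0 °C to rt; then MeOH, Bu4NF (1.5 equiv), 0 °C to rt; AcOH/aq. NH4Cl to pH 5
Reagents that add atoms: ethyl formate, CCOC=O
Why: Crossed Claisen C-formylation of the deoxybenzoin enolate should give a chelated enolate that is inert to fluoride, so the aryl silyl ether is cleaved in the same flask (methanol also strips any formate from the tertiary alcohol) and mild acidification releases the hydrogen-bonded (Z)-enol.

Step 13
Reactants: 17 key-step precursor
Product: 20 5,8-dihydroxy-6-(3-hydroxy-3-methylbutyl)-3-[7-(methoxymethoxy)-2,2-dimethyl-2H-chromen-6-yl]-4H-chromen-4-one (2'-O-MOM ether of the target), via acylquinone 18 (not isolated), via isoflavone-5,8-quinone 19 (not isolated)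
Conditions: PhI(OAc)2 (2.2 equiv, in portions), MeCN/H2O 3:1 (0.01 M), 0 °C then rt 30 min; then aq. Na2S2O4, EtOAc, rt, argon
Reagents that add atoms: water, O
Why: Proposed new method: the C8 phenol binds to trivalent iodine, water enters at C5 and methanol leaves, giving acylquinone 18; its C8a, conjugated to both the side-chain ketone and the C5 carbonyl, is then captured by the oxygen of the (Z)-enol, and a proton shift re-aromatises ring A. The closest known reactions are the PhI(OAc)2 oxidation of 4-methoxyphenols to quinones and the conjugate addition of oxygen nucleophiles to 2-acyl-1,4-benzoquinones; running both in one flask with an enol as the nucleophile is not established. Ring C closes by a 6-endo-trig oxa-Michael addition that forms O1–C8a, and no stereocentre is created. What the step needs is regioselectivity for C8a over the classical condensation through the oxygen on C5; the substrate secures it because that oxygen is capped as a methyl ether until oxidation turns it into a carbonyl, C7 is only singly activated and is offered nothing but a neutral tertiary alcohol, and the enol carbon cannot reach the ring. Because the first-formed hydroquinone should be oxidised more easily than the starting phenol, a second equivalent of oxidant is used on purpose to carry everything to quinone 19 (the aqueous medium also opens any cyclic ketal formed by the tertiary alcohol at C5), and Na2S2O4 then returns the hydroquinone.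

Step 14
Reactants: 20 2'-O-MOM ether of the target
Product: 21 5,8-dihydroxy-3-(7-hydroxy-2,2-dimethyl-2H-chromen-6-yl)-6-(3-hydroxy-3-methylbutyl)-4H-chromen-4-one
Conditions: 2 M aq. HCl/MeOH 1:5, degassed, argon, 35–40 °C
Reagents that add atoms: none
Why: Acid-catalysed acetal cleavage should remove the phenolic MOM ether at temperatures where an isolated tertiary alcohol ionises far more slowly, the chromene is untouched and exclusion of air protects the hydroquinone.

**Compound list**

1 | 2,5-dihydroxyacetophenone | CC(=O)c1cc(O)ccc1O | starting material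
2 | 1-[2-hydroxy-5-(triisopropylsilyloxy)phenyl]ethanone | CC(=O)c1cc(O[Si](C(C)C)(C(C)C)C(C)C)ccc1O | intermediate
3 | 1-[3-bromo-2-hydroxy-5-(triisopropylsilyloxy)phenyl]ethanone | CC(=O)c1cc(O[Si](C(C)C)(C(C)C)C(C)C)cc(Br)c1O | intermediate
4 | 1-[3-bromo-2-methoxy-5-(triisopropylsilyloxy)phenyl]ethanone | CC(=O)c1cc(O[Si](C(C)C)(C(C)C)C(C)C)cc(Br)c1OC | intermediate
5 | 2-methylbut-3-yn-2-ol | CC(C)(O)C#C | starting material
6 | 1-[3-(3-hydroxy-3-methylbut-1-ynyl)-2-methoxy-5-(triisopropylsilyloxy)phenyl]ethanone | CC(=O)c1cc(O[Si](C(C)C)(C(C)C)C(C)C)cc(C#CC(C)(C)O)c1OC | intermediate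
7 | 1-[3-(3-hydroxy-3-methylbutyl)-2-methoxy-5-(triisopropylsilyloxy)phenyl]ethanone (ring-A ketone) | CC(=O)c1cc(O[Si](C(C)C)(C(C)C)C(C)C)cc(CCC(C)(C)O)c1OC | intermediate
8 | resorcinol | Oc1cccc(O)c1 | starting material
9 | 3-methylbut-2-enoic acid | CC(C)=CC(=O)O | starting material
10 | 7-hydroxy-2,2-dimethylchroman-4-one | CC1(C)CC(=O)c2ccc(O)cc2O1 | intermediate
11 | 7-(methoxymethoxy)-2,2-dimethylchroman-4-one | CC1(C)CC(=O)c2ccc(OCOC)cc2O1 | intermediate
12 | 6-bromo-7-(methoxymethoxy)-2,2-dimethylchroman-4-one | CC1(C)CC(=O)c2cc(Br)c(OCOC)cc2O1 | intermediate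
13 | 6-bromo-7-(methoxymethoxy)-2,2-dimethylchroman-4-ol (racemic) | CC1(C)CC(O)c2cc(Br)c(OCOC)cc2O1 | intermediate
14 | 6-bromo-7-(methoxymethoxy)-2,2-dimethyl-2H-chromene (ring-B bromide) | CC1(C)C=Cc2cc(Br)c(OCOC)cc2O1 | intermediate
15 | 1-[3-(3-hydroxy-3-methylbutyl)-2-methoxy-5-(triisopropylsilyloxy)phenyl]-2-[7-(methoxymethoxy)-2,2-dimethyl-2H-chromen-6-yl]ethan-1-one | COc1c(CCC(C)(C)O)cc(O[Si](C(C)C)(C(C)C)C(C)C)cc1C(=O)Cc1cc2c(cc1OCOC)OC(C)(C)C=C2 | intermediate
16 | (Z)-3-hydroxy-1-[3-(3-hydroxy-3-methylbutyl)-2-methoxy-5-(triisopropylsilyloxy)phenyl]-2-[7-(methoxymethoxy)-2,2-dimethyl-2H-chromen-6-yl]prop-2-en-1-one (present as its sodium enolate) | COc1c(CCC(C)(C)O)cc(O[Si](C(C)C)(C(C)C)C(C)C)cc1C(=O)/C(=C\O)c1cc2c(cc1OCOC)OC(C)(C)C=C2 | intermediate (not isolated)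
17 | (Z)-3-hydroxy-1-[5-hydroxy-3-(3-hydroxy-3-methylbutyl)-2-methoxyphenyl]-2-[7-(methoxymethoxy)-2,2-dimethyl-2H-chromen-6-yl]prop-2-en-1-one | COc1c(CCC(C)(C)O)cc(O)cc1C(=O)/C(=C\O)c1cc2c(cc1OCOC)OC(C)(C)C=C2 | intermediate
18 | 2-{(Z)-3-hydroxy-2-[7-(methoxymethoxy)-2,2-dimethyl-2H-chromen-6-yl]prop-2-enoyl}-6-(3-hydroxy-3-methylbutyl)cyclohexa-2,5-diene-1,4-dione | O=C1C(CCC(C)(C)O)=CC(=O)C=C1C(=O)/C(=C\O)c1cc2c(cc1OCOC)OC(C)(C)C=C2 | intermediate (not isolated)
19 | 6-(3-hydroxy-3-methylbutyl)-3-[7-(methoxymethoxy)-2,2-dimethyl-2H-chromen-6-yl]-4H-chromene-4,5,8-trione | CC(C)(O)CCC1=CC(=O)c2occ(-c3cc4c(cc3OCOC)OC(C)(C)C=C4)c(=O)c2C1=O | intermediate (not isolated)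
20 | 5,8-dihydroxy-6-(3-hydroxy-3-methylbutyl)-3-[7-(methoxymethoxy)-2,2-dimethyl-2H-chromen-6-yl]-4H-chromen-4-one | CC(C)(O)CCc1cc(O)c2occ(-c3cc4c(cc3OCOC)OC(C)(C)C=C4)c(=O)c2c1O | intermediate
21 | 5,8-dihydroxy-3-(7-hydroxy-2,2-dimethyl-2H-chromen-6-yl)-6-(3-hydroxy-3-methylbutyl)-4H-chromen-4-one | CC(C)(O)CCc1cc(O)c2occ(-c3cc4c(cc3O)OC(C)(C)C=C4)c(=O)c2c1O | target

**Totals**

Total steps: 14. Longest linear sequence: 9 steps (steps 1–5 and 11–14; the ring-B branch, steps 6–10 and 11–14, is equally long).

**Steps most likely to fail**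

1. Step 13 (key step). The iodane may attack the electron-rich enol carbon, the acylquinone may be consumed by intermolecular Michael addition or redox exchange before the ring closes, or the excess oxidant may degrade ring B. The fallback uses known chemistry only: ring C is closed first by the classical condensation of a phenol oxygen already placed on C8a, and the hydroquinone is unmasked before the oxidisable ring B is attached. It sets out from 14 and 5 and comes back at 20.
 - 1-(2-Hydroxy-3,6-dimethoxyphenyl)ethanone F1, a known acetophenone with the acetyl group between two oxygens (Fries rearrangement of 2,5-dimethoxyphenyl acetate with BF3·OEt2), would be brominated para to the phenol (NBS, MeCN) to 1-(5-bromo-2-hydroxy-3,6-dimethoxyphenyl)ethanone F2.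
 - Sonogashira coupling with 5 under the conditions of step 4 would give 1-[2-hydroxy-5-(3-hydroxy-3-methylbut-1-ynyl)-3,6-dimethoxyphenyl]ethanone F3, and hydrogenation (H2, 10% Pd/C) would give 1-[2-hydroxy-5-(3-hydroxy-3-methylbutyl)-3,6-dimethoxyphenyl]ethanone F4.
 - Condensation with Me2NCH(OMe)2 would give (E)-3-(dimethylamino)-1-[2-hydroxy-5-(3-hydroxy-3-methylbutyl)-3,6-dimethoxyphenyl]prop-2-en-1-one F5, which I2 in MeOH should cyclise through its only free ortho phenol to 6-(3-hydroxy-3-methylbutyl)-3-iodo-5,8-dimethoxy-4H-chromen-4-one F6.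
 - Oxidative demethylation with (NH4)2Ce(NO3)6 in aqueous MeCN would give 6-(3-hydroxy-3-methylbutyl)-3-iodo-4H-chromene-4,5,8-trione F7, and Na2S2O4 would reduce it to 5,8-dihydroxy-6-(3-hydroxy-3-methylbutyl)-3-iodo-4H-chromen-4-one F8.
 - Bromide 14 would be converted by Miyaura borylation (B2pin2, Pd(dppf)Cl2, KOAc, dioxane, 85 °C) into 2-[7-(methoxymethoxy)-2,2-dimethyl-2H-chromen-6-yl]-4,4,5,5-tetramethyl-1,3,2-dioxaborolane F9.
 - Suzuki–Miyaura coupling of F8 with F9 (Pd(dppf)Cl2, K2CO3, degassed dioxane/H2O, 80 °C) would return to 20.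

2. Step 11. Oxidative addition into the electron-rich, ortho-substituted bromide may be slower than base-induced self-condensation of the methyl ketone, or the alkoxide base may strip the silyl ether and stall the catalyst. The fallback reverses the polarity, with ring A as the electrophile and ring B as the boronate; it sets out from 7 and 14 and comes back at 16.
 - Ketone 7 and Me2NCH(OMe)2 (toluene, 100 °C) would give (E)-3-(dimethylamino)-1-[3-(3-hydroxy-3-methylbutyl)-2-methoxy-5-(triisopropylsilyloxy)phenyl]prop-2-en-1-one F10.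
 - α-Iodination (I2, K2CO3, CH2Cl2, 0 °C) would give (Z)-3-(dimethylamino)-2-iodo-1-[3-(3-hydroxy-3-methylbutyl)-2-methoxy-5-(triisopropylsilyloxy)phenyl]prop-2-en-1-one F11.
 - Suzuki–Miyaura coupling with the boronate F9 made from 14 as above (Pd(dppf)Cl2, K3PO4, dioxane/H2O, 80 °C) would give (E)-3-(dimethylamino)-1-[3-(3-hydroxy-3-methylbutyl)-2-methoxy-5-(triisopropylsilyloxy)phenyl]-2-[7-(methoxymethoxy)-2,2-dimethyl-2H-chromen-6-yl]prop-2-en-1-one F12.
 - Brief hydrolysis with dilute aqueous HCl in THF at 0 °C to rt, where the vinylogous amide should hydrolyse much faster than the MOM ether, would give 16, which is desilylated with Bu4NF as in the second stage of step 12. This path also bypasses the formylation.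

3. Step 12. Formylation at the hindered benzylic carbon may stay incomplete or go to oxygen, and retro-Claisen loss of the formyl group may set in during the fluoride stage. The fallback introduces the one-carbon unit by amide-acetal condensation instead of a Claisen reaction; it sets out from 15 and comes back at 17.
 - Desilylation first (Bu4NF, AcOH, THF, 0 °C) would give 1-[5-hydroxy-3-(3-hydroxy-3-methylbutyl)-2-methoxyphenyl]-2-[7-(methoxymethoxy)-2,2-dimethyl-2H-chromen-6-yl]ethan-1-one F13.
 - Heating with tert-butoxybis(dimethylamino)methane (toluene, 80 °C; not a methylating agent, so the free phenol is safe) would give (E)-3-(dimethylamino)-1-[5-hydroxy-3-(3-hydroxy-3-methylbutyl)-2-methoxyphenyl]-2-[7-(methoxymethoxy)-2,2-dimethyl-2H-chromen-6-yl]prop-2-en-1-one F14.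
 - Hydrolysis with dilute aqueous HCl in THF at 0 °C to rt would give 17.

Further compounds
F1 | step 13 | 1-(2-hydroxy-3,6-dimethoxyphenyl)ethanone | CC(=O)c1c(O)c(OC)ccc1OC
F2 | step 13 | 1-(5-bromo-2-hydroxy-3,6-dimethoxyphenyl)ethanone | CC(=O)c1c(O)c(OC)cc(Br)c1OC
F3 | step 13 | 1-[2-hydroxy-5-(3-hydroxy-3-methylbut-1-ynyl)-3,6-dimethoxyphenyl]ethanone | CC(=O)c1c(O)c(OC)cc(C#CC(C)(C)O)c1OC
F4 | step 13 | 1-[2-hydroxy-5-(3-hydroxy-3-methylbutyl)-3,6-dimethoxyphenyl]ethanone | CC(=O)c1c(O)c(OC)cc(CCC(C)(C)O)c1OC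
F5 | step 13 | (E)-3-(dimethylamino)-1-[2-hydroxy-5-(3-hydroxy-3-methylbutyl)-3,6-dimethoxyphenyl]prop-2-en-1-one | CN(C)/C=C/C(=O)c1c(O)c(OC)cc(CCC(C)(C)O)c1OC
F6 | step 13 | 6-(3-hydroxy-3-methylbutyl)-3-iodo-5,8-dimethoxy-4H-chromen-4-one | COc1cc(CCC(C)(C)O)c(OC)c2c(=O)c(I)coc12
F7 | step 13 | 6-(3-hydroxy-3-methylbutyl)-3-iodo-4H-chromene-4,5,8-trione | CC(C)(O)CCC1=CC(=O)c2occ(I)c(=O)c2C1=O
F8 | step 13 | 5,8-dihydroxy-6-(3-hydroxy-3-methylbutyl)-3-iodo-4H-chromen-4-one | CC(C)(O)CCc1cc(O)c2occ(I)c(=O)c2c1O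
F9 | step 13 | 2-[7-(methoxymethoxy)-2,2-dimethyl-2H-chromen-6-yl]-4,4,5,5-tetramethyl-1,3,2-dioxaborolane | COCOc1cc2c(cc1B1OC(C)(C)C(C)(C)O1)C=CC(C)(C)O2
F10 | step 11 | (E)-3-(dimethylamino)-1-[3-(3-hydroxy-3-methylbutyl)-2-methoxy-5-(triisopropylsilyloxy)phenyl]prop-2-en-1-one | COc1c(CCC(C)(C)O)cc(O[Si](C(C)C)(C(C)C)C(C)C)cc1C(=O)/C=C/N(C)C
F11 | step 11 | (Z)-3-(dimethylamino)-2-iodo-1-[3-(3-hydroxy-3-methylbutyl)-2-methoxy-5-(triisopropylsilyloxy)phenyl]prop-2-en-1-one | COc1c(CCC(C)(C)O)cc(O[Si](C(C)C)(C(C)C)C(C)C)cc1C(=O)/C(I)=C/N(C)C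
F12 | step 11 | (E)-3-(dimethylamino)-1-[3-(3-hydroxy-3-methylbutyl)-2-methoxy-5-(triisopropylsilyloxy)phenyl]-2-[7-(methoxymethoxy)-2,2-dimethyl-2H-chromen-6-yl]prop-2-en-1-one | COc1c(CCC(C)(C)O)cc(O[Si](C(C)C)(C(C)C)C(C)C)cc1C(=O)/C(=C/N(C)C)c1cc2c(cc1OCOC)OC(C)(C)C=C2
F13 | step 12 | 1-[5-hydroxy-3-(3-hydroxy-3-methylbutyl)-2-methoxyphenyl]-2-[7-(methoxymethoxy)-2,2-dimethyl-2H-chromen-6-yl]ethan-1-one | COc1c(CCC(C)(C)O)cc(O)cc1C(=O)Cc1cc2c(cc1OCOC)OC(C)(C)C=C2
F14 | step 12 | (E)-3-(dimethylamino)-1-[5-hydroxy-3-(3-hydroxy-3-methylbutyl)-2-methoxyphenyl]-2-[7-(methoxymethoxy)-2,2-dimethyl-2H-chromen-6-yl]prop-2-en-1-one | COc1c(CCC(C)(C)O)cc(O)cc1C(=O)/C(=C/N(C)C)c1cc2c(cc1OCOC)OC(C)(C)C=C2
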